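5 questions are asked, and one constant read from eta serves the tank among them.

| setting | eta | theta | gamma | dawn | spring | noon | midnight |
|---|---|---|---|---|---|---|---|
| substrate | 0.25 M | 0.12 M | 0.19 M | 0.25 M | 0.25 M | 0.25 M | 0.25 M (fed, over 4.80 d) |
| coupling partner | 0.125 M | 0.125 M | 0.125 M | 0.125 M | 0.125 M (fed, over 4.80 d) | 0.125 M | 0.125 M |
| free catalyst | 0.50 mM | 0.50 mM | 0.50 mM | 0.50 mM | 0.50 mM | 0.50 mM | 0.50 mM |
| remark | run made earlier | run made earlier | run made earlier | a closed flask charged with all of it at once and left for 6.0 d | all but coupling partner at the start; coupling partner goes in evenly over 4.80 d, the run ends at 6.0 d | a single well-mixed tank run continuously and read at steady state, 6.0 d in it on average | all but substrate at the start; substrate goes in evenly over 4.80 d, the run ends at 6.0 d |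
| time |  |  |  | 6.0 d | 6.0 d |  | 6.0 d |

- eta (time / d: target / %, substrate / %): 0.500: 30.1, 69.7; 0.833: 42.3, 59.4; 1.04: 45.0, 55.0; 1.67: 49.5, 49.1; 2.50: 49.6, 49.7; 4.00: 50.3, 50.2; 6.00: 50.2, 49.9
- theta (time / d: target / %, substrate / %): 1.04: 81.6, 20.0; 2.08: 98.6, 1.7; 3.00: 101.2, 0; 4.00: 99.0, 0.3; 5.00: 99.7, 0; 6.00: 99.3, 0.4; 8.00: 99.8, 0
- gamma (time / d: target / %, substrate / %): 0.625: 44.3, 55.7; 0.833: 52.8, 46.6; 1.25: 62.0, 38.5; 2.08: 64.8, 34.8; 3.00: 65.0, 34.3; 5.00: 66.0, 34.0; 8.00: 65.8, 33.9

(readings scatter by 0.5 percentage points)

- the set-up with the highest amount of target at the outlet or at the end, in percent of the substrate put in ("none" if the first two lie within 2 percentage points) (dawn / spring / noon / midnight / none)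
- amount of target at the outlet or at the end, in percent of the substrate put in, dawn
- amount of target at the outlet or at the end, in percent of the substrate put in, spring
- amount of target at the outlet or at the end, in percent of the substrate put in, noon
- amount of target at the outlet or at the end, in percent of the substrate put in, midnight

- the stated concentrations are those of everything mixed, before any reaction; amounts are the same in each set-up
- the feed brings no volume worth counting
- the earlier runs were made in a closed, stirred flask

Target read 0.126 M at the last point of eta and 0.125 M at the last point of gamma, against a partner charge of 0.125 M, while theta, with substrate at 0.12 M, below its partner, read 99.8% of its own substrate. Coupling partner is therefore the limiting reagent, and the ceiling for these set-ups is 50.0% of the substrate. Dawn repeats eta's charge, so it is expected at that ceiling.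

The partner's remainder, ceiling less target, fell in eta between 0.500 d and 1.04 d with a pseudo-first-order rate constant of 2.56 d⁻¹, the clearing constant k, a reading that carries the scatter. If the remainder falls first-order with this k, a steady tank with mean residence time τ holds a remainder of ceiling/(1 + kτ), so my reckoning puts noon 3.1 percentage points short, at 46.9%. Spring runs 1.20 d past its feed, longer than 1/k, 0.391 d. Midnight has fed substrate equal to the partner charge by 2.40 d and then has 3.60 d, far longer than 1/k. Both are expected near the ceiling, which makes the top a tie.

The forecast gives dawn 50%, spring 49.9%, noon 48.1%, midnight 49.9% and best none: “The top values tie, so best is none.” Its noon stands 1.2 points above my reckoning.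

The flasks give dawn 50.0%, spring 50.0%, noon 48.0%, midnight 50.0% and best none.

    2 catalyst intermediate B → spent catalyst (k = 380 M⁻¹ h⁻¹)
    catalyst intermediate C → free catalyst + target (k = 63.0 h⁻¹)
    substrate + free catalyst → catalyst intermediate A (k = 320 M⁻¹ h⁻¹)
    coupling partner + catalyst intermediate A → catalyst intermediate B (k = 370 M⁻¹ h⁻¹)
    catalyst intermediate B ⇌ catalyst intermediate C (K = 1.90, k = 310 h⁻¹)

Noon stands 2 points below the ceiling, against the 3.1 points reckoned with k. For spring, k gives a lag at the end of the feed that decays to 0.19 points below the ceiling, and spring stands at 50.0%. At noon, with 51.8% of the substrate standing and 5.07 mM of partner by difference, free catalyst takes up substrate at 41.5 h⁻¹, while catalyst intermediate A takes up partner at 1.88 h⁻¹, much more slowly. Catalyst intermediate A is the resting state of noon, leaving at that 1.88 h⁻¹, slower than target leaves catalyst intermediate C at 63 h⁻¹.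

The runs were generated by integration with made-up constants; the scatter is artificial.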